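**Plan**

- The target is the trans-(3R,4R)-dibenzylbutyrolactone; the ring is numbered O1, C2 (C=O), C3, C4, C5. C5 is a lone CH2 between O1 and C4, and C4 becomes enolisable if its exocyclic benzylic carbon is carried as an aryl ketone.
- Retrosynthesis: the C4 benzylic CH2 goes back to a ketone; the lactone is then cut at C4–C5 and O1–C2 into formaldehyde and an (R)-2-benzyl-4-aryl-4-oxobutanoic acid; that acid is cut at C3–C4 into an acyl oxazolidinone enolate and a phenacyl bromide.
- Forward: the chain is joined first (C3–C4 by auxiliary alkylation), the only ring closes in the formaldehyde step, and the ketone oxygen and the phenol benzyl ether are removed together at the end.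
- Stereochemistry: C3 comes from the (S)-4-benzyloxazolidin-2-one-directed alkylation; C4 is set trans to it by equilibration α to the ketone.

Key step: step 6

Step 1
Reactants: 1 3-(4-hydroxy-3-methoxyphenyl)propanoic acid (dihydroferulic acid)
Product: 2 3-[4-(benzyloxy)-3-methoxyphenyl]propanoic acid
Conditions: BnBr (1.3 equiv), NaOH (2.5 equiv), EtOH/H2O, reflux; then 2 M HCl
Reagents that add atoms: benzyl bromide, BrCc1ccccc1
Why: Williamson ether synthesis; in aqueous ethanolic hydroxide the phenoxide is far more nucleophilic than the carboxylate, so only the guaiacol oxygen is benzylated and the acid is recovered on acidification.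

Step 2
Reactants: 2 3-[4-(benzyloxy)-3-methoxyphenyl]propanoic acid; 3 (S)-4-benzyloxazolidin-2-one
Product: 5 (S)-4-benzyl-3-{3-[4-(benzyloxy)-3-methoxyphenyl]propanoyl}oxazolidin-2-one, via mixed pivalic anhydride 4 (not isolated)
Conditions: PivCl (1.1 equiv), Et3N (2.5 equiv), THF, −20 °C; then 3, LiCl, −20 °C to rt
Reagents that add atoms: none
Why: N-acylation of the oxazolidinone through a mixed anhydride with LiCl/Et3N activation; the nucleophile attacks the unhindered acyl group and not the pivaloyl carbonyl.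

Step 3
Reactants: 6 1-(3,4,5-trimethoxyphenyl)ethan-1-one (3',4',5'-trimethoxyacetophenone)
Product: 7 2-bromo-1-(3,4,5-trimethoxyphenyl)ethan-1-one
Conditions: CuBr2 (2.0 equiv), EtOAc/CHCl3 (1:1), reflux
Reagents that add atoms: copper dibromide (CuBr2), Br[Cu]Br
Why: King–Ostrum α-bromination; CuBr2 brominates the enol of the aryl methyl ketone at the methyl group and spares the ring, which the acyl group deactivates.

Step 4
Reactants: 5 (S)-4-benzyl-3-{3-[4-(benzyloxy)-3-methoxyphenyl]propanoyl}oxazolidin-2-one; 7 2-bromo-1-(3,4,5-trimethoxyphenyl)ethan-1-one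
Product: 9 (S)-4-benzyl-3-{(R)-2-[4-(benzyloxy)-3-methoxybenzyl]-4-oxo-4-(3,4,5-trimethoxyphenyl)butanoyl}oxazolidin-2-one, via sodium Z-enolate 8 (not isolated)
Conditions: NaN(SiMe3)2 (1.1 equiv), THF, −78 °C; then 7 (1.3 equiv), −78 to −45 °C; AcOH quench
Reagents that add atoms: none
Why: Evans asymmetric alkylation; the chelated sodium Z-enolate displaces bromide from the reactive phenacyl bromide (SN2) on the face away from the C4 benzyl group of the auxiliary, which sets the new centre as R.

Step 5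
Reactants: 9 (S)-4-benzyl-3-{(R)-2-[4-(benzyloxy)-3-methoxybenzyl]-4-oxo-4-(3,4,5-trimethoxyphenyl)butanoyl}oxazolidin-2-one
Product: 11 (R)-2-[4-(benzyloxy)-3-methoxybenzyl]-4-oxo-4-(3,4,5-trimethoxyphenyl)butanoic acid, via peroxy acid 10 (not isolated)
Conditions: LiOH·H2O (2 equiv), 30% H2O2 (4 equiv), THF/H2O (3:1), 0 °C; then aq. Na2SO3; 1 M HCl to pH 2
Reagents that add atoms: hydrogen peroxide, OO
Why: Hydroperoxide cleavage of the Evans imide; LiOOH attacks the exocyclic carbonyl, sulfite reduces the peracid, the cold conditions leave the α-centre intact, and an aryl ketone without a free ortho or para hydroxyl is not oxidised.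

Step 6
Reactants: 11 (R)-2-[4-(benzyloxy)-3-methoxybenzyl]-4-oxo-4-(3,4,5-trimethoxyphenyl)butanoic acid; 12 formaldehyde
Product: 15 (3R,4R)-3-[4-(benzyloxy)-3-methoxybenzyl]-4-(3,4,5-trimethoxybenzoyl)dihydrofuran-2(3H)-one, via hydroxymethyl keto acid 13 (not isolated), via cis keto lactone 14 (not isolated)
Conditions: 37% aq. HCHO (1.3 equiv), 0.5 M NaOH (1.2 equiv), THF/H2O, 0 °C to rt; 2 M HCl to pH 1, 40 °C; crude lactone: DBU (0.1 equiv), CH2Cl2, rt
Reagents that add atoms: none
Why: The hydroxide left over after salt formation reversibly enolises the CH2 next to the aryl ketone of 11, the only acidic C–H of the carboxylate salt, and the enolate adds to formaldehyde in a crossed aldol reaction that forms C4–C5; on acidification the primary alcohol of 13 attacks the free carboxyl and closes the lactone at O1–C2 by a 5-exo-trig acyl substitution. The closest known reaction is the aqueous-base condensation of 3-aroylpropanoic acids with formalin to 4-aroyl-γ-butyrolactones, applied here to a 2-substituted member of that class. The new C4 centre is α to the ketone, so catalytic DBU should equilibrate the cis epimer 14 through the enolate to the trans lactone 15, in which the aroyl group lies anti to the C3 benzyl group fixed in step 4. C3 should be safe, because aqueous hydroxide does not remove a carboxylate α-hydrogen and DBU does not remove the lactone α-hydrogen in the presence of the far more acidic ketone α-hydrogen; ring opening by β-elimination of O1 from the C4 enolate is the reverse of a disfavoured 5-endo-trig closure. The step needs ketone-side enolisation, a single hydroxymethylation and an untouched guaiacol ring; these are secured by the acidity gap between the two α-positions, by the small excess of formaldehyde at a carbon that becomes tertiary and hindered, and by the benzyl ether, without which the phenoxide ring would itself react with formaldehyde.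

Step 7
Reactants: 15 (3R,4R)-3-[4-(benzyloxy)-3-methoxybenzyl]-4-(3,4,5-trimethoxybenzoyl)dihydrofuran-2(3H)-one
Product: 18 (3R,4R)-3-(4-hydroxy-3-methoxybenzyl)-4-(3,4,5-trimethoxybenzyl)dihydrofuran-2(3H)-one, via phenolic keto lactone 16 (not isolated), via benzylic carbinol 17 (not isolated)
Conditions: H2 (3 atm), 10% Pd/C, AcOH, HClO4 (cat.), rt
Reagents that add atoms: none
Why: Catalytic hydrogenolysis; Pd/C cleaves the benzyl aryl ether and, under acid catalysis, takes the electron-rich aryl ketone through the benzylic carbinol to the methylene group, after which neither C3 nor C4 is enolisable toward the lost carbonyl and the trans arrangement is kept.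

**Compound list**

1 | 3-(4-hydroxy-3-methoxyphenyl)propanoic acid (dihydroferulic acid) | COc1cc(CCC(=O)O)ccc1O | starting material
2 | 3-[4-(benzyloxy)-3-methoxyphenyl]propanoic acid | COc1cc(CCC(=O)O)ccc1OCc1ccccc1 | intermediate
3 | (S)-4-benzyloxazolidin-2-one | O=C1OC[C@H](Cc2ccccc2)N1 | starting material
4 | 3-[4-(benzyloxy)-3-methoxyphenyl]propanoic pivalic anhydride | COc1cc(CCC(=O)OC(=O)C(C)(C)C)ccc1OCc1ccccc1 | intermediate (not isolated)
5 | (S)-4-benzyl-3-{3-[4-(benzyloxy)-3-methoxyphenyl]propanoyl}oxazolidin-2-one | COc1cc(CCC(=O)N2[C@@H](Cc3ccccc3)COC2=O)ccc1OCc1ccccc1 | intermediate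
6 | 1-(3,4,5-trimethoxyphenyl)ethan-1-one | CC(=O)c1cc(OC)c(OC)c(OC)c1 | starting material
7 | 2-bromo-1-(3,4,5-trimethoxyphenyl)ethan-1-one | BrCC(=O)c1cc(OC)c(OC)c(OC)c1 | intermediate
8 | sodium (Z)-enolate of 5 | COc1cc(C/C=C(\[O-])N2[C@@H](Cc3ccccc3)COC2=O)ccc1OCc1ccccc1.[Na+] | intermediate (not isolated)
9 | (S)-4-benzyl-3-{(R)-2-[4-(benzyloxy)-3-methoxybenzyl]-4-oxo-4-(3,4,5-trimethoxyphenyl)butanoyl}oxazolidin-2-one | COc1cc(C[C@H](CC(=O)c2cc(OC)c(OC)c(OC)c2)C(=O)N2[C@@H](Cc3ccccc3)COC2=O)ccc1OCc1ccccc1 | intermediate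
10 | (R)-2-[4-(benzyloxy)-3-methoxybenzyl]-4-oxo-4-(3,4,5-trimethoxyphenyl)butaneperoxoic acid | COc1cc(C[C@H](CC(=O)c2cc(OC)c(OC)c(OC)c2)C(=O)OO)ccc1OCc1ccccc1 | intermediate (not isolated)
11 | (R)-2-[4-(benzyloxy)-3-methoxybenzyl]-4-oxo-4-(3,4,5-trimethoxyphenyl)butanoic acid | COc1cc(C[C@H](CC(=O)c2cc(OC)c(OC)c(OC)c2)C(=O)O)ccc1OCc1ccccc1 | intermediate (key-step precursor)
12 | formaldehyde | C=O | starting material
13 | (2R)-2-[4-(benzyloxy)-3-methoxybenzyl]-3-(hydroxymethyl)-4-oxo-4-(3,4,5-trimethoxyphenyl)butanoic acid, both C3 epimers | COc1cc(C[C@H](C(CO)C(=O)c2cc(OC)c(OC)c(OC)c2)C(=O)O)ccc1OCc1ccccc1 | intermediate (not isolated)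
14 | (3R,4S)-3-[4-(benzyloxy)-3-methoxybenzyl]-4-(3,4,5-trimethoxybenzoyl)dihydrofuran-2(3H)-one (cis epimer) | COc1cc(C[C@H]2C(=O)OC[C@H]2C(=O)c2cc(OC)c(OC)c(OC)c2)ccc1OCc1ccccc1 | intermediate (not isolated)
15 | (3R,4R)-3-[4-(benzyloxy)-3-methoxybenzyl]-4-(3,4,5-trimethoxybenzoyl)dihydrofuran-2(3H)-one | COc1cc(C[C@H]2C(=O)OC[C@@H]2C(=O)c2cc(OC)c(OC)c(OC)c2)ccc1OCc1ccccc1 | intermediate (key-step product)
16 | (3R,4R)-3-(4-hydroxy-3-methoxybenzyl)-4-(3,4,5-trimethoxybenzoyl)dihydrofuran-2(3H)-one | COc1cc(C[C@H]2C(=O)OC[C@@H]2C(=O)c2cc(OC)c(OC)c(OC)c2)ccc1O | intermediate (not isolated)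
17 | (3R,4R)-3-(4-hydroxy-3-methoxybenzyl)-4-[hydroxy(3,4,5-trimethoxyphenyl)methyl]dihydrofuran-2(3H)-one, both carbinol epimers | COc1cc(C[C@H]2C(=O)OC[C@@H]2C(O)c2cc(OC)c(OC)c(OC)c2)ccc1O | intermediate (not isolated)
18 | (3R,4R)-3-(4-hydroxy-3-methoxybenzyl)-4-(3,4,5-trimethoxybenzyl)dihydrofuran-2(3H)-one | COc1cc(C[C@H]2C(=O)OC[C@@H]2Cc2cc(OC)c(OC)c(OC)c2)ccc1O | target

**Step count**

Total: 7 steps. Longest linear sequence: 6 steps (steps 1, 2, 4, 5, 6, 7, from dihydroferulic acid); step 3 is a one-step side branch.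

**Steps most likely to fail**

Step 6. Under base the aldol adduct may lose water to the α-methylene ketone, from which double-bond migration would erode C3, or it may take up a second formaldehyde. The fallback moves the C4–C5 bond formation to neutral Lewis-acid conditions. It sets out from 11, which would be esterified (Me3SiCHN2, MeOH/toluene) to methyl (R)-2-[4-(benzyloxy)-3-methoxybenzyl]-4-oxo-4-(3,4,5-trimethoxyphenyl)butanoate F1. Me3SiOTf/Et3N in CH2Cl2 would convert the ketone to the silyl enol ether methyl (R,Z)-2-[4-(benzyloxy)-3-methoxybenzyl]-4-(3,4,5-trimethoxyphenyl)-4-[(trimethylsilyl)oxy]but-3-enoate F2. A Mukaiyama aldol reaction with aqueous formaldehyde catalysed by Yb(OTf)3 in THF/H2O would give the hydroxymethyl keto ester methyl (2R)-2-[4-(benzyloxy)-3-methoxybenzyl]-3-(hydroxymethyl)-4-oxo-4-(3,4,5-trimethoxyphenyl)butanoate F3. Catalytic TsOH in warm toluene followed by catalytic DBU would lactonise and equilibrate it, coming back to the route at 15.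

Step 4. Proton transfer from the acidic CH2Br group of the bromoketone to the imide enolate, or attack at the ketone carbonyl, may outrun the SN2 displacement and leave unreacted imide. The fallback builds the aryl ketone by acylation instead. It sets out from 5, whose sodium enolate would be alkylated with tert-butyl bromoacetate to tert-butyl (R)-4-[(S)-4-benzyl-2-oxooxazolidin-3-yl]-3-[4-(benzyloxy)-3-methoxybenzyl]-4-oxobutanoate F4. TFA/Et3SiH in CH2Cl2 would free (R)-4-[(S)-4-benzyl-2-oxooxazolidin-3-yl]-3-[4-(benzyloxy)-3-methoxybenzyl]-4-oxobutanoic acid F5. Oxalyl chloride with catalytic DMF would give (R)-4-[(S)-4-benzyl-2-oxooxazolidin-3-yl]-3-[4-(benzyloxy)-3-methoxybenzyl]-4-oxobutanoyl chloride F6. A Negishi acylation with (3,4,5-trimethoxyphenyl)zinc chloride (from 5-bromo-1,2,3-trimethoxybenzene, Mg, then ZnCl2) and Pd(PPh3)4 (zerovalent palladium) in THF would install the ketone, coming back to the route at 9 with the same configuration.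

Step 7. In the acidic medium the benzylic carbinol may lose water to a styrene-type alkene before its C–O bond is hydrogenolysed; this would erase C4 and allow hydrogen to add from the face that gives the cis lactone. The reduction may also stall at the carbinol. The fallback removes the carbonyl oxygen without a cationic intermediate. It sets out from 15, which ethane-1,2-dithiol and BF3·OEt2 in CH2Cl2 would convert to (3R,4R)-3-[4-(benzyloxy)-3-methoxybenzyl]-4-[2-(3,4,5-trimethoxyphenyl)-1,3-dithiolan-2-yl]dihydrofuran-2(3H)-one F7. Raney Ni in refluxing EtOH would desulfurise it to (3R,4R)-3-[4-(benzyloxy)-3-methoxybenzyl]-4-(3,4,5-trimethoxybenzyl)dihydrofuran-2(3H)-one F8. H2 over 10% Pd/C in neutral EtOAc would then remove the benzyl ether, coming back to the route at 18.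

**Further compounds**

F1 | step 6 | methyl (R)-2-[4-(benzyloxy)-3-methoxybenzyl]-4-oxo-4-(3,4,5-trimethoxyphenyl)butanoate | COc1cc(C[C@H](CC(=O)c2cc(OC)c(OC)c(OC)c2)C(=O)OC)ccc1OCc1ccccc1
F2 | step 6 | methyl (R,Z)-2-[4-(benzyloxy)-3-methoxybenzyl]-4-(3,4,5-trimethoxyphenyl)-4-[(trimethylsilyl)oxy]but-3-enoate | COc1cc(C[C@H](/C=C(\O[Si](C)(C)C)c2cc(OC)c(OC)c(OC)c2)C(=O)OC)ccc1OCc1ccccc1
F3 | step 6 | methyl (2R)-2-[4-(benzyloxy)-3-methoxybenzyl]-3-(hydroxymethyl)-4-oxo-4-(3,4,5-trimethoxyphenyl)butanoate, both C3 epimers | COc1cc(C[C@H](C(CO)C(=O)c2cc(OC)c(OC)c(OC)c2)C(=O)OC)ccc1OCc1ccccc1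
F4 | step 4 | tert-butyl (R)-4-[(S)-4-benzyl-2-oxooxazolidin-3-yl]-3-[4-(benzyloxy)-3-methoxybenzyl]-4-oxobutanoate | COc1cc(C[C@H](CC(=O)OC(C)(C)C)C(=O)N2[C@@H](Cc3ccccc3)COC2=O)ccc1OCc1ccccc1
F5 | step 4 | (R)-4-[(S)-4-benzyl-2-oxooxazolidin-3-yl]-3-[4-(benzyloxy)-3-methoxybenzyl]-4-oxobutanoic acid | COc1cc(C[C@H](CC(=O)O)C(=O)N2[C@@H](Cc3ccccc3)COC2=O)ccc1OCc1ccccc1
F6 | step 4 | (R)-4-[(S)-4-benzyl-2-oxooxazolidin-3-yl]-3-[4-(benzyloxy)-3-methoxybenzyl]-4-oxobutanoyl chloride | COc1cc(C[C@H](CC(=O)Cl)C(=O)N2[C@@H](Cc3ccccc3)COC2=O)ccc1OCc1ccccc1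
F7 | step 7 | (3R,4R)-3-[4-(benzyloxy)-3-methoxybenzyl]-4-[2-(3,4,5-trimethoxyphenyl)-1,3-dithiolan-2-yl]dihydrofuran-2(3H)-one | COc1cc(C[C@H]2C(=O)OC[C@@H]2C3(SCCS3)c3cc(OC)c(OC)c(OC)c3)ccc1OCc1ccccc1
F8 | step 7 | (3R,4R)-3-[4-(benzyloxy)-3-methoxybenzyl]-4-(3,4,5-trimethoxybenzyl)dihydrofuran-2(3H)-one | COc1cc(C[C@H]2C(=O)OC[C@@H]2Cc2cc(OC)c(OC)c(OC)c2)ccc1OCc1ccccc1
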